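**Plan**
- Numbering used throughout, also in names: ring O1, O2, C3 (methoxy ketal carbon), C4, C5, C6 (the CH that carries Ca, the CH2 of the acetic acid arm). The target is the (3R,6S) acid, with OMe and the acid arm cis.
- Retrosynthetic cuts, in order: the C(sp)–C(sp2) bond of the enyne; then O1–C6, C3–O2 and C3–OMe of the dioxane in one operation; then the lactone bonds C6–Ca and O–C(=O); then C4–C5 (orthoester Claisen) and the bond from C3 to the pentynyl chain (carbomagnesiation).
- Enabling feature: C6 bears oxygen beta to the carboxyl carbon, so C6, Ca, the carboxyl carbon and one carboxyl oxygen fold back into an oxetan-2-one ring. Its strained alkyl C6–O bond is a leaving group six atoms away from a hydroperoxide oxygen that ozonolysis in methanol creates at C3.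
- Forward order: the carbon chain is built linearly, the four-membered lactone is closed, the only ring of the target (the 1,2-dioxane) closes in step 6, C3 is levelled, and the ketone chain is joined last.
- Stereochemistry: C6 comes from a catalyst-controlled ketene–aldehyde cycloaddition (R) and is passed on with inversion (S). C3 comes from thermodynamic (anomeric) equilibration. The E alkene comes from syn hydrozirconation.

Key step: step 6

Assumption: O-trimethylsilylquinidine is taken as the alkaloid pseudoenantiomer that leads to (R)-4-alkyloxetan-2-ones from unbranched aldehydes; should the sense be the opposite, O-trimethylsilylquinine takes its place and nothing else changes.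
Remark: the ring closure fixes C6 only, so its product is carried as the pair of C3 epimers and becomes the single (3R,6S) acid in step 7.
Remark: from step 6 onwards the material is a peroxide and should be handled cold, on small scale and never taken to dryness.

**Route**

Step 1
Reactants: 1 (5-chloropent-1-yn-1-yl)trimethylsilane; 2 propargyl alcohol
Product: 4 2-methylidene-7-(trimethylsilyl)hept-6-yn-1-ol, via Grignard reagent 3 (not isolated)
Conditions: 1 (2.6 equiv), Mg, I2 (cat.), THF, reflux; then 2 (1 equiv), CuI (10 mol%), THF, −10 °C to rt; aq. NH4Cl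
Reagents that add atoms: none
Why: Copper-catalysed carbomagnesiation of propargyl alcohol (anti addition directed by the chloromagnesium alkoxide, alkyl group to the internal carbon) is a standard entry to 2-substituted allylic alcohols, and the silyl group masks the acidic alkyne C–H while the Grignard reagent is formed.

Step 2
Reactants: 4 2-methylidene-7-(trimethylsilyl)hept-6-yn-1-ol; 5 triethyl orthoacetate
Product: 7 ethyl 4-methylidene-9-(trimethylsilyl)non-8-ynoate, via ketene acetal 6 (not isolated)
Conditions: 5 (5 equiv), EtCO2H (cat.), 140 °C, EtOH distilled off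
Reagents that add atoms: none
Why: Johnson–Claisen orthoester rearrangement, in which the mixed ketene acetal 6 undergoes a [3,3]-sigmatropic shift that forms C4–C5 and regenerates the 1,1-disubstituted alkene; no stereocentre arises.

Step 3
Reactants: 7 ethyl 4-methylidene-9-(trimethylsilyl)non-8-ynoate
Product: 8 ethyl 4-methylidenenon-8-ynoate
Conditions: K2CO3 (0.2 equiv), EtOH, rt
Reagents that add atoms: none
Why: Base-mediated protodesilylation of the alkynylsilane by ethoxide attack at silicon; ethanol as solvent leaves the ethyl ester unchanged.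

Step 4
Reactants: 8 ethyl 4-methylidenenon-8-ynoate
Product: 9 4-methylidenenon-8-ynal
Conditions: iBu2AlH (1.05 equiv), CH2Cl2, −78 °C; MeOH, then aq. potassium sodium tartrate
Reagents that add atoms: none
Why: Partial ester reduction with iBu2AlH stops at the tetrahedral aluminium hemiacetal at −78 °C and releases the aldehyde on work-up; alkene and alkyne are not hydroaluminated at this temperature.

Step 5
Reactants: 9 4-methylidenenon-8-ynal; 10 acetyl chloride
Product: 12 (4R)-4-(3-methylideneoct-7-yn-1-yl)oxetan-2-one, via ketene 11 (not isolated)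
Conditions: 10 (slow addition), O-trimethylsilylquinidine (10 mol%), LiClO4, iPr2NEt, CH2Cl2/Et2O, −78 °C
Reagents that add atoms: none
Why: Cinchona alkaloid–LiClO4 catalysed ketene–aldehyde [2+2] cycloaddition (acyl halide–aldehyde cyclocondensation), in which the alkaloid adds to ketene 11 to give a chiral ammonium enolate whose face-selective aldol addition to the LiClO4-activated aldehyde and lactonization set C6 as R under catalyst control.

Step 6
Reactants: 12 (4R)-4-(3-methylideneoct-7-yn-1-yl)oxetan-2-one
Product: 15 2-[(6S)-3-methoxy-3-(pent-4-yn-1-yl)-1,2-dioxan-6-yl]acetic acid (both C3 epimers), via carbonyl oxide 13 (not isolated), via methoxy hydroperoxide 14 (not isolated)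
Conditions: O3, CH2Cl2/MeOH (4:1), Sudan Red 7B, −78 °C; N2 purge; evaporation with toluene below 20 °C; same flask: Cs2CO3 (2 equiv), DMF (0.01 M), 0 °C to rt; cold 1 M HCl to pH 3
Reagents that add atoms: ozone, [O-][O+]=O; methanol, CO
Why: Proposed new method: ozone cycloadds to the electron-rich 1,1-disubstituted alkene and the adduct fragments to formaldehyde and carbonyl oxide 13, which methanol captures as methoxy hydroperoxide 14 (C3–O2 and C3–OMe formed); after methanol and formaldehyde are stripped, Cs2CO3 generates the peroxide anion, which displaces the lactone oxygen at C6 (O1–C6) and leaves the caesium carboxylate. The closest known reactions are the SN2 alkyl–oxygen opening of beta-lactones by azide, thiolate and sulfonamide anions and the base-mediated cyclization of hydroperoxy ketals onto sulfonates, epoxides and oxetanes. The 1,2-dioxane closes in a 6-exo-tet mode. C6 is set by inversion at the lactone carbon (4R in 12 becomes 6S), while the new centre C3 is not controlled at this stage and both epimers are expected. The step needs ozone to take the alkene and spare the terminal alkyne, which the far higher nucleophilicity of the alkene and the dye end point secure, and it needs alkyl rather than acyl attack on the lactone, which is secured by the tether (acyl attack would demand an eight-membered perester), by the absence of methanol once base is present and by high dilution. Elimination is not expected because the lactone enolate cannot align with the C6–O bond, and the carboxylate product does not undergo retro-addition.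

Step 7
Reactants: 15 2-[(6S)-3-methoxy-3-(pent-4-yn-1-yl)-1,2-dioxan-6-yl]acetic acid (both C3 epimers)
Product: 16 2-[(3R,6S)-3-methoxy-3-(pent-4-yn-1-yl)-1,2-dioxan-6-yl]acetic acid
Conditions: Amberlyst 15 (H+ form, cat.), MeOH (10 equiv), CH2Cl2, 0 °C to rt; filtration; chromatography, minor 3S epimer resubmitted
Reagents that add atoms: methanol, CO
Why: Acid-catalysed ketal equilibration (anomerization) through the C3 oxocarbenium ion should favour the 3R epimer, which has the methoxy group axial (anomeric effect with O2) and both carbon chains equatorial; C6 is untouched, and catalytic acid with little methanol at 0 °C should exchange the ketal well before Fischer esterification of the acid sets in.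

Step 8
Reactants: 17 dec-9-yn-1-ol
Product: 19 (E)-10-iododec-9-en-1-ol, via alkenylzirconium 18 (not isolated)
Conditions: Cp2Zr(H)Cl (2.5 equiv), THF, rt, dark; I2, 0 °C; aq. Na2S2O3
Reagents that add atoms: iodine, II
Why: Hydrozirconation–iodination, in which syn addition of Zr–H across the terminal alkyne places zirconium on the terminal carbon and iodinolysis with retention gives the E-iodoalkene; one further equivalent of the hydride is consumed by the hydroxyl group.

Step 9
Reactants: 19 (E)-10-iododec-9-en-1-ol
Product: 20 (E)-10-iododec-9-enal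
Conditions: Dess–Martin periodinane, CH2Cl2, 0 °C to rt
Reagents that add atoms: none
Why: Dess–Martin oxidation of the primary alcohol to the aldehyde under neutral conditions that leave the alkenyl iodide and its geometry untouched.

Step 10
Reactants: 20 (E)-10-iododec-9-enal
Product: 21 (E)-11-iodoundec-10-en-2-ol (racemic)
Conditions: MeMgBr (1.2 equiv), THF, −78 °C; aq. NH4Cl
Reagents that add atoms: methylmagnesium bromide, C[Mg]Br
Why: Grignard addition to the aldehyde at low temperature, where no magnesium–iodine exchange occurs at the alkenyl iodide; the new carbinol centre is racemic and is erased in the next step.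

Step 11
Reactants: 21 (E)-11-iodoundec-10-en-2-ol (racemic)
Product: 22 (E)-11-iodoundec-10-en-2-one
Conditions: Dess–Martin periodinane, CH2Cl2, 0 °C to rt
Reagents that add atoms: none
Why: Dess–Martin oxidation of the secondary alcohol to the methyl ketone.

Step 12
Reactants: 16 2-[(3R,6S)-3-methoxy-3-(pent-4-yn-1-yl)-1,2-dioxan-6-yl]acetic acid; 22 (E)-11-iodoundec-10-en-2-one
Product: 23 2-[(3R,6S)-3-methoxy-3-[(6E)-15-oxohexadec-6-en-4-yn-1-yl]-1,2-dioxan-6-yl]acetic acid
Conditions: Pd(PPh3)4 (5 mol%), CuI (10 mol%), Et3N (5 equiv), degassed THF, rt; aq. NaH2PO4 (pH 4)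
Reagents that add atoms: none
Why: Sonogashira coupling, in which zerovalent palladium inserts into the alkenyl C–I bond with retention of the E geometry and couples with the alkynylcopper species (RC≡CCu) formed from the terminal alkyne; the acid travels as its triethylammonium salt, and dialkyl peroxyketals are known to survive Pd/Cu cross-coupling at room temperature.

**Compound list**
1 | (5-chloropent-1-yn-1-yl)trimethylsilane | C[Si](C)(C)C#CCCCCl | starting material
2 | propargyl alcohol (prop-2-yn-1-ol) | C#CCO | starting material
3 | [5-(trimethylsilyl)pent-4-yn-1-yl]magnesium chloride | C[Si](C)(C)C#CCCC[Mg]Cl | intermediate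
4 | 2-methylidene-7-(trimethylsilyl)hept-6-yn-1-ol | C=C(CO)CCCC#C[Si](C)(C)C | intermediate
5 | triethyl orthoacetate (1,1,1-triethoxyethane) | CC(OCC)(OCC)OCC | starting material
6 | (6-{[(1-ethoxyethenyl)oxy]methyl}hept-6-en-1-yn-1-yl)trimethylsilane (mixed ketene acetal of 4) | C=C(OCC)OCC(=C)CCCC#C[Si](C)(C)C | intermediate
7 | ethyl 4-methylidene-9-(trimethylsilyl)non-8-ynoate | CCOC(=O)CCC(=C)CCCC#C[Si](C)(C)C | intermediate
8 | ethyl 4-methylidenenon-8-ynoate | CCOC(=O)CCC(=C)CCCC#C | intermediate
9 | 4-methylidenenon-8-ynal | O=CCCC(=C)CCCC#C | intermediate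
10 | acetyl chloride | CC(=O)Cl | starting material
11 | ketene (ethenone) | C=C=O | intermediate
12 | (4R)-4-(3-methylideneoct-7-yn-1-yl)oxetan-2-one | C=C(CCCC#C)CC[C@@H]1CC(=O)O1 | intermediate
13 | carbonyl oxide of (4R)-4-(3-oxooct-7-yn-1-yl)oxetan-2-one | [O-][O+]=C(CCCC#C)CC[C@@H]1CC(=O)O1 | intermediate
14 | (4R)-4-(3-hydroperoxy-3-methoxyoct-7-yn-1-yl)oxetan-2-one (both epimers at the ketal carbon) | COC(OO)(CCCC#C)CC[C@@H]1CC(=O)O1 | intermediate
15 | 2-[(6S)-3-methoxy-3-(pent-4-yn-1-yl)-1,2-dioxan-6-yl]acetic acid (both C3 epimers) | COC1(CCCC#C)CC[C@@H](CC(=O)O)OO1 | intermediate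
16 | 2-[(3R,6S)-3-methoxy-3-(pent-4-yn-1-yl)-1,2-dioxan-6-yl]acetic acid | CO[C@@]1(CCCC#C)CC[C@@H](CC(=O)O)OO1 | intermediate
17 | dec-9-yn-1-ol | C#CCCCCCCCCO | starting material
18 | (E)-alkenylzirconocene chloride of 17, hydroxyl bound as the Cp2Zr(Cl) alkoxide | Cl[Zr](/C=C/CCCCCCCCO[Zr](Cl)(C1C=CC=C1)C1C=CC=C1)(C1C=CC=C1)C1C=CC=C1 | intermediate
19 | (E)-10-iododec-9-en-1-ol | OCCCCCCCC/C=C/I | intermediate
20 | (E)-10-iododec-9-enal | O=CCCCCCCC/C=C/I | intermediate
21 | (E)-11-iodoundec-10-en-2-ol (racemic) | CC(O)CCCCCCC/C=C/I | intermediate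
22 | (E)-11-iodoundec-10-en-2-one | CC(=O)CCCCCCC/C=C/I | intermediate
23 | 2-[(3R,6S)-3-methoxy-3-[(6E)-15-oxohexadec-6-en-4-yn-1-yl]-1,2-dioxan-6-yl]acetic acid (CNP0165935.1) | CO[C@@]1(CCCC#C/C=C/CCCCCCCC(C)=O)CC[C@@H](CC(=O)O)OO1 | target

**Count**
Total steps: 12. Longest linear sequence: 8 (steps 1–7 and 12); the iodoalkenyl ketone takes 4 steps (8–11).

**Steps most likely to fail**

Step 6. What may go wrong: acyl instead of alkyl attack of peroxide anions on the lactone between molecules (perester oligomers); base-induced loss of the hydroperoxide through adducts with residual formaldehyde; over-ozonation of the alkyne. The fallback uses known chemistry and sets out from 12. Reduction with LiBH4 in THF should give (3R)-6-methylideneundec-10-yne-1,3-diol F1. Selective silylation of the primary hydroxyl (tBuPh2SiCl, imidazole, CH2Cl2, 0 °C) should give (3R)-1-[tert-butyl(diphenyl)silyl]oxy-6-methylideneundec-10-yn-3-ol F2. Mesylation (MsCl, Et3N) should give (3R)-1-[tert-butyl(diphenyl)silyl]oxy-6-methylideneundec-10-yn-3-yl methanesulfonate F3; with the carboxyl carbon held at the alcohol level, this sulfonate cannot eliminate to an enoate. Ozonolysis in CH2Cl2/MeOH should give the hydroperoxy ketal, (3R)-1-[tert-butyl(diphenyl)silyl]oxy-6-hydroperoxy-6-methoxyundec-10-yn-3-yl methanesulfonate F4. KOtBu with 18-crown-6 in toluene should close it with inversion to tert-butyl{2-[(6S)-3-methoxy-3-(pent-4-yn-1-yl)-1,2-dioxan-6-yl]ethoxy}diphenylsilane F5. Desilylation with Bu4NF should give 2-[(6S)-3-methoxy-3-(pent-4-yn-1-yl)-1,2-dioxan-6-yl]ethanol F6, and oxidation with TEMPO and PhI(OAc)2 in MeCN/H2O comes back to the route at 15.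

Step 7. What may go wrong: Fischer esterification of the acid competing with ketal exchange; acid-promoted opening of the peroxyketal; an equilibrium that is not biased enough. The fallback sets out from 15 and makes the esterification deliberate. TsOH in methanol at rt should esterify and equilibrate at the same time to give methyl 2-[(3R,6S)-3-methoxy-3-(pent-4-yn-1-yl)-1,2-dioxan-6-yl]acetate F7, from which the minor 3S ester is removed by chromatography. Hydrolysis with LiOH in THF/H2O at 0 °C comes back to the route at 16.

Step 12. What may go wrong: reduction of the O–O bond by phosphine or copper; oxidative homocoupling of the alkyne; slow turnover with the carboxylate present. The fallback reverses the polarity of the coupling and avoids copper and amine. From 16, NBS with catalytic AgNO3 in acetone should give 2-[(3R,6S)-3-(5-bromopent-4-yn-1-yl)-3-methoxy-1,2-dioxan-6-yl]acetic acid F8. From 22, borylation with B2pin2, PdCl2(PPh3)2, PPh3 and KOPh in toluene at 50 °C should give, with retention, (E)-11-(4,4,5,5-tetramethyl-1,3,2-dioxaborolan-2-yl)undec-10-en-2-one F9. Suzuki–Miyaura coupling of F8 with F9 (Pd(PPh3)4, K3PO4, THF/H2O, rt) comes back to the route at 23.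

**Further compounds**
F1 | step 6 | (3R)-6-methylideneundec-10-yne-1,3-diol | C=C(CCCC#C)CC[C@@H](O)CCO
F2 | step 6 | (3R)-1-[tert-butyl(diphenyl)silyl]oxy-6-methylideneundec-10-yn-3-ol | C=C(CCCC#C)CC[C@@H](O)CCO[Si](c1ccccc1)(c1ccccc1)C(C)(C)C
F3 | step 6 | (3R)-1-[tert-butyl(diphenyl)silyl]oxy-6-methylideneundec-10-yn-3-yl methanesulfonate | C=C(CCCC#C)CC[C@@H](OS(C)(=O)=O)CCO[Si](c1ccccc1)(c1ccccc1)C(C)(C)C
F4 | step 6 | (3R)-1-[tert-butyl(diphenyl)silyl]oxy-6-hydroperoxy-6-methoxyundec-10-yn-3-yl methanesulfonate (both epimers at the ketal carbon) | COC(OO)(CCCC#C)CC[C@@H](OS(C)(=O)=O)CCO[Si](c1ccccc1)(c1ccccc1)C(C)(C)C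
F5 | step 6 | tert-butyl{2-[(6S)-3-methoxy-3-(pent-4-yn-1-yl)-1,2-dioxan-6-yl]ethoxy}diphenylsilane (both C3 epimers) | COC1(CCCC#C)CC[C@@H](CCO[Si](c2ccccc2)(c2ccccc2)C(C)(C)C)OO1
F6 | step 6 | 2-[(6S)-3-methoxy-3-(pent-4-yn-1-yl)-1,2-dioxan-6-yl]ethanol (both C3 epimers) | COC1(CCCC#C)CC[C@@H](CCO)OO1
F7 | step 7 | methyl 2-[(3R,6S)-3-methoxy-3-(pent-4-yn-1-yl)-1,2-dioxan-6-yl]acetate | CO[C@@]1(CCCC#C)CC[C@@H](CC(=O)OC)OO1
F8 | step 12 | 2-[(3R,6S)-3-(5-bromopent-4-yn-1-yl)-3-methoxy-1,2-dioxan-6-yl]acetic acid | CO[C@@]1(CCCC#CBr)CC[C@@H](CC(=O)O)OO1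
F9 | step 12 | (E)-11-(4,4,5,5-tetramethyl-1,3,2-dioxaborolan-2-yl)undec-10-en-2-one | CC(=O)CCCCCCC/C=C/B1OC(C)(C)C(C)(C)O1
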